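## Retrosynthetic overview
1. End game: the free hydrogen sulfate comes from its potassium salt, which comes from the 5,3'-di-O-benzyl tetrabutylammonium sulfate (protonation, cation exchange, hydrogenolysis).
2. Key disconnection (new step): the C3–O bond is made with the sulfate already attached, from the C3-lithiated protected flavone and peroxydisulfate.
3. Ring C is the only ring built (rings A and B are bought as arenes). The O1–C2 bond is closed by I2/DMSO oxidative cyclisation of a 2'-hydroxychalcone.
4. The chalcone Cα=Cβ bond comes from Claisen–Schmidt condensation of mono-O-benzylated 2',6'-dihydroxy-4'-methoxyacetophenone (ring A) with O-benzylisovanillin (ring B).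

Assumption 1: the target is a flat, achiral flavonol with no stereocentre, so "single enantiomer" needs no action; the E-alkene of 4 and C2 of transient 5 are erased in step 3.
Assumption 2: the SMILES shows the free hydrogen sulfate, so the route ends by protonating the stable potassium salt 10, which is the storage form.
Assumption 3: bis(tetrabutylammonium) peroxydisulfate is taken as a known shelf reagent (bought, or extracted into CH2Cl2 from aqueous K2S2O8/n-Bu4NHSO4) and is dried before use.

## Route

Step 1
Reactants: 1 2',6'-dihydroxy-4'-methoxyacetophenone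
Product: 2 2'-benzyloxy-6'-hydroxy-4'-methoxyacetophenone
Conditions: BnBr (1.05 equiv), K2CO3 (1.1 equiv), acetone, reflux
Reagents that add atoms: benzyl bromide, BrCc1ccccc1
Why: Williamson ether synthesis on two equivalent phenols stops at mono-alkylation, because the remaining OH is locked in a strong hydrogen bond to the acetyl C=O and reacts much more slowly.

Step 2
Reactants: 2 2'-benzyloxy-6'-hydroxy-4'-methoxyacetophenone; 3 3-benzyloxy-4-methoxybenzaldehyde (O-benzylisovanillin)
Product: 4 (E)-3,6'-bis(benzyloxy)-2'-hydroxy-4,4'-dimethoxychalcone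
Conditions: 50% aq KOH, EtOH, rt; then dilute HCl to pH 5
Reagents that add atoms: none
Why: Claisen–Schmidt aldol condensation with a non-enolisable aldehyde, followed by E1cB loss of water, gives the thermodynamically favoured E-enone, and the benzyl and methyl ethers are inert to base.

Step 3
Reactants: 4 (E)-3,6'-bis(benzyloxy)-2'-hydroxy-4,4'-dimethoxychalcone
Product: 6 5-(benzyloxy)-2-[3-(benzyloxy)-4-methoxyphenyl]-7-methoxy-4H-chromen-4-one, via racemic flavanone 5 (not isolated)
Conditions: I2 (10 mol%), DMSO, 130 °C; aq Na2S2O3 work-up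
Reagents that add atoms: none
Why: In this iodine-catalysed oxidative cyclisation, oxa-Michael closure forms ring C, α-iodination and HI elimination aromatise it, and DMSO re-oxidises HI to I2.

Step 4
Reactants: 6 5-(benzyloxy)-2-[3-(benzyloxy)-4-methoxyphenyl]-7-methoxy-4H-chromen-4-one
Product: 8 tetrabutylammonium 5-(benzyloxy)-2-[3-(benzyloxy)-4-methoxyphenyl]-7-methoxy-4-oxo-4H-chromen-3-yl sulfate, via 3-lithioflavone 7 (not isolated)
Conditions: LDA (commercial solution, 1.2 equiv), THF, −78 °C, 1 h; cannulate into (n-Bu4N)2S2O8 (2.0 equiv), THF–DMPU, −78 → −40 °C; aq NH4Cl, CH2Cl2 ion-pair extraction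
Reagents that add atoms: bis(tetrabutylammonium) peroxydisulfate, CCCC[N+](CCCC)(CCCC)CCCC.CCCC[N+](CCCC)(CCCC)CCCC.[O-]S(=O)(=O)OOS(=O)(=O)[O-]
Why: Proposed new method: electrophilic sulfooxylation of a vinyllithium, in which the C3–H lithiation of a fully O-protected flavone by LDA is established and the new event is SN2-type attack of the C3 carbanion on a peroxide oxygen of S2O8(2−) (weak O–O bond, low σ*, Li+ bridging the carbanion and a sulfonyl oxygen, sulfate as leaving group), so the C3–O bond forms with the sulfate attached and only at the metalated carbon; a competing single-electron transfer gives a vinyl radical/SO4 radical-anion pair whose in-cage collapse leads to the same product; the closest known reaction types are the Elbs persulfate oxidation (phenolate carbon attacking the same O–O bond) and the oxygenation of organolithiums with bis(trimethylsilyl) peroxide or lithium tert-butyl peroxide; the low temperature suppresses β-elimination of 7 to the ynone phenolate.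

Step 5
Reactants: 8 tetrabutylammonium 5-(benzyloxy)-2-[3-(benzyloxy)-4-methoxyphenyl]-7-methoxy-4-oxo-4H-chromen-3-yl sulfate
Product: 10 potassium ombuin 3-O-sulfate, via debenzylated tetrabutylammonium salt 9 (not isolated)
Conditions: H2 (1 atm), 10% Pd/C, MeOH–THF, rt; filter; sat. KOAc in MeOH, 0 °C, collect precipitate
Reagents that add atoms: potassium acetate, CC(=O)[O-].[K+]
Why: Neutral catalytic hydrogenolysis cleaves both benzyl aryl ethers while the sulfate monoester anion and the tetrasubstituted C2=C3 bond stay intact, and salt metathesis is driven by the low solubility of the potassium salt in methanol.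

Step 6
Reactants: 10 potassium ombuin 3-O-sulfate
Product: 11 ombuin 3-O-sulfate (5-hydroxy-2-(3-hydroxy-4-methoxyphenyl)-7-methoxy-4-oxo-4H-chromen-3-yl hydrogen sulfate)
Conditions: 0.1 M aq HCl (1.05 equiv), 0 °C, 5 min; C18 cartridge (cold H2O wash, MeOH elution); freeze-dry, store at −20 °C
Reagents that add atoms: none
Why: This is a simple potassium-for-proton salt metathesis, where brief cold contact with dilute acid avoids hydrolysis of the sulfate and the reversed-phase wash removes the inorganic salt.

## Compound list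
1 | 2',6'-dihydroxy-4'-methoxyacetophenone | CC(=O)c1c(O)cc(OC)cc1O | starting material
2 | 2'-benzyloxy-6'-hydroxy-4'-methoxyacetophenone | CC(=O)c1c(O)cc(OC)cc1OCc1ccccc1 | intermediate
3 | 3-benzyloxy-4-methoxybenzaldehyde | COc1ccc(C=O)cc1OCc1ccccc1 | starting material
4 | (E)-1-[2-(benzyloxy)-6-hydroxy-4-methoxyphenyl]-3-[3-(benzyloxy)-4-methoxyphenyl]prop-2-en-1-one | COc1cc(O)c(C(=O)/C=C/c2ccc(OC)c(OCc3ccccc3)c2)c(OCc2ccccc2)c1 | intermediate
5 | racemic 5-(benzyloxy)-2-[3-(benzyloxy)-4-methoxyphenyl]-7-methoxychroman-4-one (not isolated) | COc1cc(OCc2ccccc2)c2c(c1)OC(c1ccc(OC)c(OCc3ccccc3)c1)CC2=O | intermediate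
6 | 5-(benzyloxy)-2-[3-(benzyloxy)-4-methoxyphenyl]-7-methoxy-4H-chromen-4-one | COc1cc(OCc2ccccc2)c2c(=O)cc(-c3ccc(OC)c(OCc4ccccc4)c3)oc2c1 | intermediate
7 | 3-lithio derivative of 6 (not isolated) | COc1cc(OCc2ccccc2)c2c(=O)c([Li])c(-c3ccc(OC)c(OCc4ccccc4)c3)oc2c1 | intermediate
8 | tetrabutylammonium 5,3'-di-O-benzylombuin 3-O-sulfate | COc1cc(OCc2ccccc2)c2c(=O)c(OS(=O)(=O)[O-])c(-c3ccc(OC)c(OCc4ccccc4)c3)oc2c1.CCCC[N+](CCCC)(CCCC)CCCC | intermediate
9 | tetrabutylammonium ombuin 3-O-sulfate (not isolated) | COc1cc(O)c2c(=O)c(OS(=O)(=O)[O-])c(-c3ccc(OC)c(O)c3)oc2c1.CCCC[N+](CCCC)(CCCC)CCCC | intermediate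
10 | potassium ombuin 3-O-sulfate | COc1cc(O)c2c(=O)c(OS(=O)(=O)[O-])c(-c3ccc(OC)c(O)c3)oc2c1.[K+] | intermediate
11 | ombuin 3-O-sulfate (achiral) | COc1cc(O)c2c(=O)c(OS(=O)(=O)O)c(-c3ccc(OC)c(O)c3)oc2c1 | target

## Step count and risks
Total steps: 6. Longest linear sequence: 6 (1 → 2 → 4 → 6 → 8 → 10 → 11).

**Step 4 (new reaction, highest risk).**
- The vinyllithium may be oxidised without C–O formation, which returns 6. It may also fragment, or be quenched by a poorly soluble or wet oxidant.
- The fallback uses known chemistry only, sets out from 6 and comes back at 8.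
- Dimethyldioxirane (acetone/CH2Cl2, 0 °C) epoxidises C2=C3 to the racemic flavone 2,3-epoxide F1.
- A catalytic amount of p-TsOH isomerises this to 5,3'-di-O-benzylombuin F2, whose only free hydroxyl is 3-OH.
- Carbodiimide-mediated sulfation (DCC, n-Bu4NHSO4, pyridine, rt) then delivers 8 directly as its tetrabutylammonium salt.

**Step 5 (hydrogenolysis in the presence of the sulfate).**
- Debenzylation of the chelation-prone 5-O-benzyl group may be slow. Ring C may be partly reduced, or sulfate may be lost on an acidic catalyst.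
- The fallback reverses the order of events. It sets out from 6 and comes back at 9.
- Compound 6 is taken through F1 to F2 as above, and F2 is hydrogenolysed first (H2, Pd/C, EtOAc–MeOH) to ombuin F3.
- F3 is sulfated site-selectively with DCC/n-Bu4NHSO4 in pyridine. This reagent esterifies flavonol 3-, 7- and 4'-hydroxyls but not the chelated 5-OH or the 3'-OH.
- Because positions 7 and 4' of F3 are methylated, only the 3-OH reacts to give 9. The KOAc exchange to 10 then follows as in the route.

**Step 3 (I2/DMSO at 130 °C).**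
- The HI formed may cleave the peri 5-O-benzyl ether or give an incomplete flavanone-to-flavone conversion.
- The fallback builds ring C by a Baker–Venkataraman sequence instead of from the chalcone. It sets out from 2 and comes back at 6.
- Compound 2 is O-acylated with commercial 3-benzyloxy-4-methoxybenzoic acid (EDC·HCl, DMAP, CH2Cl2) to give the aryl ester F4.
- KOH in pyridine at 50 °C causes the acyl migration to the 1,3-diketone F5.
- NaOAc/AcOH at 100 °C cyclodehydrates F5 to 6 without any oxidant or iodide.

## Further compounds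
F1 | step 4 | racemic 2,3-epoxide of 6 (1a,7a-dihydro-oxireno[b]chromen-7-one, cis-fused) | COc1cc(OCc2ccccc2)c2c(c1)OC1(c3ccc(OC)c(OCc4ccccc4)c3)OC1C2=O
F2 | step 4 | 5,3'-di-O-benzylombuin (5-(benzyloxy)-2-[3-(benzyloxy)-4-methoxyphenyl]-3-hydroxy-7-methoxy-4H-chromen-4-one) | COc1cc(OCc2ccccc2)c2c(=O)c(O)c(-c3ccc(OC)c(OCc4ccccc4)c3)oc2c1
F3 | step 5 | ombuin (3,5,3'-trihydroxy-7,4'-dimethoxyflavone) | COc1cc(O)c2c(=O)c(O)c(-c3ccc(OC)c(O)c3)oc2c1
F4 | step 3 | 2-acetyl-3-(benzyloxy)-5-methoxyphenyl 3-(benzyloxy)-4-methoxybenzoate | CC(=O)c1c(OCc2ccccc2)cc(OC)cc1OC(=O)c1ccc(OC)c(OCc2ccccc2)c1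
F5 | step 3 | 1-[2-(benzyloxy)-6-hydroxy-4-methoxyphenyl]-3-[3-(benzyloxy)-4-methoxyphenyl]propane-1,3-dione | COc1cc(O)c(C(=O)CC(=O)c2ccc(OC)c(OCc3ccccc3)c2)c(OCc2ccccc2)c1
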